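**Plan**

1. Numbering used below (daucane type): C1 = quaternary ring-fusion carbon with methyl, C2–C3 = CH2, C4 = isopropyl carbinol, C5 = ring-fusion CH, C6 = ester carbon, C7=C8(Me), C9 = CHOH, C10 = CH2; cyclopentane = C1–C5, cycloheptene = C1, C5–C10.
2. Retrosynthesis: cut C9–OH (enone reduction), C7=C8 and the C8 methyl (α-chemistry of a C9 ketone), the ester C–O, then C5–H/C6–O (hydroboration of a C5=C6 alkene); cut the resulting hydroazulenone at C5–C1 and C6–C7 in one operation; cut the open chain at C1=C10 (olefination) and trace C1–C6 to a cyclohexene cleaved at C1=C6.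
3. Enabling feature: the seven-membered ring is a two-carbon unit C5–C6 bonded to both ends of the five-carbon arc C7–C8–C9–C10–C1, whose middle carbon C9 carries oxygen. The arc is therefore a 1-siloxy-1-alkenylcyclopropane (C9 with C8/C7, alkene C10=C1), C5–C6 is an alkyne, and the cyclopentane carbons C2–C3–C4 are the tether, so a rhodium-catalysed intramolecular (5+2) cycloaddition closes both rings and creates the quaternary C1.
4. Forward order: (S)-terpinen-4-ol (supplies C1–C6, the C1 methyl, the isopropyl group and the C4 centre) is ring-opened; the siloxycyclopropane is built on the methyl ketone; the CH2–CHO arm becomes the alkyne; the cycloaddition forms the five- and seven-membered rings together; methylation, hydroboration, acylation, dehydrogenation and reduction finish the route.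
5. Stereochemistry: C4 from the chiral pool; C1 by 1,3-induction from C4 in the cycloaddition; C5 and C6 together by syn hydroboration on the face opposite the angular methyl; C9 by hydride delivery opposite the angular methyl.

Key step: step 7

Assumption: (S)-(+)-terpinen-4-ol is used enantiomerically pure (commercial material of lower optical purity would first be enriched); no bond to its carbinol carbon is broken, so its configuration becomes that of C4.

**Step 1**
Reactants: 1 (S)-terpinen-4-ol
Product: 2 tert-butyldimethyl{[(1S)-4-methyl-1-(propan-2-yl)cyclohex-3-en-1-yl]oxy}silane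
Conditions: TBSOTf, 2,6-lutidine, CH2Cl2, 0 °C to rt
Reagents that add atoms: tert-butyldimethylsilyl trifluoromethanesulfonate, CC(C)(C)[Si](C)(C)OS(=O)(=O)C(F)(F)F
Why: Silyl triflate silylation of the hindered tertiary alcohol masks the future C4 hydroxyl as an ether that should survive ozonolysis, organometallic and basic steps; the stereocentre is not touched.

**Step 2**
Reactants: 2 silyl ether
Product: 4 (5S)-5-[(tert-butyldimethylsilyl)oxy]-7,7-dimethoxy-5-(propan-2-yl)heptan-2-one, via keto aldehyde 3 (not isolated)
Conditions: O3, CH2Cl2/MeOH, −78 °C; Me2S, −78 °C to rt; then HC(OMe)3, PPTS (cat.), MeOH, rt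
Reagents that add atoms: ozone, [O-][O+]=O; trimethyl orthoformate, COC(OC)OC
Why: Criegee ozonolysis of the only alkene opens the ring to the C1 methyl ketone and the C6 aldehyde, and mild acid-catalysed acetalisation should take only the far more electrophilic aldehyde, which differentiates the two carbonyl groups.

**Step 3**
Reactants: 4 keto acetal; 5 triethyl phosphonoacetate
Product: 6 ethyl (2E,6S)-6-[(tert-butyldimethylsilyl)oxy]-8,8-dimethoxy-3-methyl-6-(propan-2-yl)oct-2-enoate
Conditions: NaH, THF, 0 °C to 50 °C
Reagents that add atoms: none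
Why: Horner–Wadsworth–Emmons olefination of the methyl ketone should give mainly the E enoate (ester trans to the longer chain, thermodynamic control of the oxaphosphetane), the minor Z isomer being removed by chromatography.

**Step 4**
Reactants: 6 enoate
Product: 7 1-[(1E,5S)-5-[(tert-butyldimethylsilyl)oxy]-7,7-dimethoxy-2-methyl-5-(propan-2-yl)hept-1-en-1-yl]cyclopropan-1-ol
Conditions: EtMgBr (3 equiv), Ti(OiPr)4 (0.3 equiv), THF, 0 °C to rt
Reagents that add atoms: ethylmagnesium bromide, CC[Mg]Br
Why: Kulinkovich cyclopropanation, in which the titanacyclopropane from EtMgBr and Ti(OiPr)4 adds twice to the ester carbonyl; the β,β-disubstituted C=C is too hindered to exchange onto titanium, so the alkene and its geometry should be retained.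

**Step 5**
Reactants: 7 cyclopropanol
Product: 9 (3S,6E)-3-[(tert-butyldimethylsilyl)oxy]-6-methyl-3-(propan-2-yl)-7-{1-[(triethylsilyl)oxy]cyclopropyl}hept-6-enal, via collidinium salt 8 (not isolated)
Conditions: TESOTf, 2,4,6-collidine, CH2Cl2, 0 °C; then H2O
Reagents that add atoms: triethylsilyl trifluoromethanesulfonate, CC[Si](CC)(CC)OS(=O)(=O)C(F)(F)F; water, O
Why: The silyl triflate/pyridine base pair silylates the cyclopropanol and converts the dimethyl acetal through an N,O-acetal pyridinium salt into the aldehyde on aqueous quench (chemoselective non-acidic acetal cleavage), conditions that should spare the vinylcyclopropyl ether and the tertiary silyl ether.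

**Step 6**
Reactants: 9 aldehyde
Product: 11 (3R,6E)-3-[(tert-butyldimethylsilyl)oxy]-6-methyl-3-(propan-2-yl)-7-{1-[(triethylsilyl)oxy]cyclopropyl}hept-6-en-1-yne, via alkenyl nonaflate 10 (not isolated)
Conditions: C4F9SO2F, P2-Et phosphazene base, DMF, −30 °C to rt
Reagents that add atoms: none
Why: One-pot enolate O-sulfonylation and base-induced elimination of the alkenyl nonaflate (known conversion of an enolisable aldehyde RCH2CHO into the terminal alkyne RC≡CH without change of carbon count); C4 is not involved and only its descriptor changes.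

**Step 7**
Reactants: 11 enyne
Product: 13 (3R,8aR)-3-[(tert-butyldimethylsilyl)oxy]-8a-methyl-3-(propan-2-yl)-2,3,5,6,8,8a-hexahydroazulen-7(1H)-one, via silyl enol ether 12 (not isolated)
Conditions: [Rh(CO)2Cl]2 (5 mol%), toluene (0.02 M), 90 °C; then TBAF, AcOH, THF, 0 °C
Reagents that add atoms: none
Why: Monovalent rhodium inserts into a C9–CH2 bond of the donor-substituted cyclopropane to give a σ-alkyl/π-allyl complex of trivalent rhodium, the tethered alkyne inserts at the allyl terminus C1 (bond C1–C5), and reductive elimination from the eight-membered rhodacycle forms C6–C7, leaving the C9=C10 silyl enol ether that buffered fluoride converts into the ketone; the closest known reaction type is the rhodium-catalysed intramolecular (5+2) cycloaddition of alkyne-tethered vinylcyclopropanes, which tolerates 1-siloxy groups and alkene substitution that generates quaternary carbons. The cyclopentane is closed in the insertion step by a 5-exo attack of C1 on the proximal alkyne carbon C5 across the tether C2–C3–C4, and the cycloheptadiene is closed by the C6–C7 reductive elimination (contraction of the rhodacyclooctadiene, formally a 7-endo closure at the distal alkyne carbon). The only new stereocentre is the quaternary C1, controlled by C4: in the ring-forming transition state both carbons flanking the developing exocyclic C5=C6 bond turn one substituent out of its plane, the future angular methyl at C1 and the isopropyl group at C4 (the slim siloxy oxygen stays near the plane beside H-6), and these two groups avoid a 1,3-syn contact by taking opposite faces, which puts the methyl cis to the C4 oxygen as the target requires. The selectivities needed are this facial choice at C1 and (5+2) cycloaddition in preference to ring expansion of the siloxyvinylcyclopropane; the two cyclopropane CH2 groups are equivalent, so no regiochemical question arises, and the E alkene carrying the tether at its terminus, the terminal alkyne and the neutral chloride-bridged catalyst are the documented arrangement for the (5+2) mode. The hindered tertiary tert-butyldimethylsilyl ether should survive the brief buffered fluoride treatment that cleaves the much more labile triethylsilyl enol ether.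

**Step 8**
Reactants: 13 ketone
Product: 15 (3R,8aR)-3-[(tert-butyldimethylsilyl)oxy]-6,8a-dimethyl-3-(propan-2-yl)-2,3,5,6,8,8a-hexahydroazulen-7(1H)-one (6RS), via lithium enolate 14 (not isolated)
Conditions: LiN(iPr)2, THF, −78 °C; MeI, −78 to −20 °C
Reagents that add atoms: iodomethane, CI
Why: Kinetic enolate formation should occur at C8 because the other α-methylene (C10) is neopentyl next to the quaternary C1, and enolate alkylation installs the C8 methyl; the new centre is left as a mixture because it becomes sp2 in step 13.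

**Step 9**
Reactants: 15 methyl ketone
Product: 16 7-ethylene ketal of 15 (6RS)
Conditions: TMSOCH2CH2OTMS, TMSOTf (cat.), CH2Cl2, −78 to −20 °C
Reagents that add atoms: 1,2-bis(trimethylsilyloxy)ethane, C[Si](C)(C)OCCO[Si](C)(C)C
Why: Silyl triflate-catalysed ketalisation under aprotic low-temperature conditions protects the C9 ketone against borane without ionising the tertiary allylic silyl ether.

**Step 10**
Reactants: 16 ketal
Product: 18 (3R,3aS,4S,8aR)-3-[(tert-butyldimethylsilyl)oxy]-7,7-(ethylenedioxy)-6,8a-dimethyl-3-(propan-2-yl)decahydroazulen-4-ol (6RS), via alkylborane 17 (not isolated)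
Conditions: BH3·THF, THF, 0 °C to rt; then NaOH, H2O2, 0 °C to rt
Reagents that add atoms: hydrogen peroxide, OO
Why: Hydroboration–oxidation places boron on the less substituted C6 and hydrogen on C5 in a syn addition; attack on the face opposite the angular methyl and the siloxy group (as in hydroboration of 5-ene steroids) should set H-5 and the C6 oxygen cis to each other and trans to the angular methyl, which is the trans ring fusion, and oxidation of the C–B bond proceeds with retention.

**Step 11**
Reactants: 18 alcohol; 19 4-methoxybenzoyl chloride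
Product: 20 (3R,3aS,4S,8aR)-3-[(tert-butyldimethylsilyl)oxy]-7,7-(ethylenedioxy)-6,8a-dimethyl-3-(propan-2-yl)decahydroazulen-4-yl 4-methoxybenzoate (6RS)
Conditions: Et3N, DMAP, CH2Cl2, rt to 40 °C
Reagents that add atoms: none
Why: Nucleophilic catalysis (DMAP) acylates the only free hydroxyl, a hindered secondary alcohol, with retention at C6.

**Step 12**
Reactants: 20 ester ketal
Product: 21 (3R,3aS,4S,8aR)-3-hydroxy-6,8a-dimethyl-7-oxo-3-(propan-2-yl)decahydroazulen-4-yl 4-methoxybenzoate (6RS)
Conditions: 48% aq. HF, MeCN, rt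
Reagents that add atoms: water, O
Why: Aqueous acidic fluoride should hydrolyse the dioxolane and cleave the tertiary silyl ether in one operation (acetal hydrolysis and Si–O cleavage), while the aryl ester and the now non-allylic tertiary alcohol are stable; acyl migration is disfavoured by the trans 1,3-relationship of the two oxygens.

**Step 13**
Reactants: 21 keto alcohol
Product: 22 (3R,3aS,4S,8aR)-3-hydroxy-6,8a-dimethyl-7-oxo-3-(propan-2-yl)-1,2,3,3a,4,7,8,8a-octahydroazulen-4-yl 4-methoxybenzoate
Conditions: IBX, DMSO, 70 °C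
Reagents that add atoms: none
Why: IBX dehydrogenation of the ketone through its more substituted enol; desaturation is only possible toward C7 because C10 adjoins the quaternary C1, so the endocyclic C7=C8 enone is expected and both C8 epimers converge.

**Step 14**
Reactants: 22 enone
Product: 23 (3R,3aS,4S,7R,8aR)-3,7-dihydroxy-6,8a-dimethyl-3-(propan-2-yl)-1,2,3,3a,4,7,8,8a-octahydroazulen-4-yl 4-methoxybenzoate (CNP0251753.2)
Conditions: NaBH4, CeCl3·7H2O, MeOH, −78 °C
Reagents that add atoms: none
Why: Luche 1,2-reduction of the enone; the angular methyl is 1,3 to the carbonyl carbon and blocks its face, so hydride should add from the opposite face and give the C9 hydroxyl cis to that methyl, with the ester untouched.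

**Compound list**

Bicyclic names use azulene locants: azulene C1 = C2, C2 = C3, C3 = C4, C3a = C5, C4 = C6, C5 = C7, C6 = C8, C7 = C9, C8 = C10, C8a = C1 of the numbering in the plan.

1 | (S)-(+)-terpinen-4-ol, (1S)-4-methyl-1-(propan-2-yl)cyclohex-3-en-1-ol | CC1=CC[C@](O)(C(C)C)CC1 | starting material
2 | tert-butyldimethyl{[(1S)-4-methyl-1-(propan-2-yl)cyclohex-3-en-1-yl]oxy}silane | CC1=CC[C@](O[Si](C)(C)C(C)(C)C)(C(C)C)CC1 | intermediate
3 | (3S)-3-[(tert-butyldimethylsilyl)oxy]-6-oxo-3-(propan-2-yl)heptanal (not isolated) | O=CC[C@](O[Si](C)(C)C(C)(C)C)(C(C)C)CCC(C)=O | intermediate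
4 | (5S)-5-[(tert-butyldimethylsilyl)oxy]-7,7-dimethoxy-5-(propan-2-yl)heptan-2-one | COC(OC)C[C@](O[Si](C)(C)C(C)(C)C)(C(C)C)CCC(C)=O | intermediate
5 | triethyl phosphonoacetate | CCOC(=O)CP(=O)(OCC)OCC | starting material
6 | ethyl (2E,6S)-6-[(tert-butyldimethylsilyl)oxy]-8,8-dimethoxy-3-methyl-6-(propan-2-yl)oct-2-enoate | CCOC(=O)/C=C(\C)CC[C@@](O[Si](C)(C)C(C)(C)C)(C(C)C)CC(OC)OC | intermediate
7 | 1-[(1E,5S)-5-[(tert-butyldimethylsilyl)oxy]-7,7-dimethoxy-2-methyl-5-(propan-2-yl)hept-1-en-1-yl]cyclopropan-1-ol | OC1(CC1)/C=C(\C)CC[C@@](O[Si](C)(C)C(C)(C)C)(C(C)C)CC(OC)OC | intermediate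
8 | 2,4,6-trimethylpyridinium N,O-acetal triflate of the C6 carbon, cyclopropanol already triethylsilylated (not isolated) | CC[Si](CC)(CC)OC1(CC1)/C=C(\C)CC[C@@](O[Si](C)(C)C(C)(C)C)(C(C)C)CC(OC)[n+]1c(C)cc(C)cc1C.[O-]S(=O)(=O)C(F)(F)F | intermediate
9 | (3S,6E)-3-[(tert-butyldimethylsilyl)oxy]-6-methyl-3-(propan-2-yl)-7-{1-[(triethylsilyl)oxy]cyclopropyl}hept-6-enal | CC[Si](CC)(CC)OC1(CC1)/C=C(\C)CC[C@@](O[Si](C)(C)C(C)(C)C)(C(C)C)CC=O | intermediate
10 | (3R,6E)-3-[(tert-butyldimethylsilyl)oxy]-6-methyl-3-(propan-2-yl)-7-{1-[(triethylsilyl)oxy]cyclopropyl}hepta-1,6-dien-1-yl nonafluorobutane-1-sulfonate, mixture of 1E and 1Z (not isolated) | CC[Si](CC)(CC)OC1(CC1)/C=C(\C)CC[C@@](O[Si](C)(C)C(C)(C)C)(C(C)C)C=COS(=O)(=O)C(F)(F)C(F)(F)C(F)(F)C(F)(F)F | intermediate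
11 | (3R,6E)-3-[(tert-butyldimethylsilyl)oxy]-6-methyl-3-(propan-2-yl)-7-{1-[(triethylsilyl)oxy]cyclopropyl}hept-6-en-1-yne | CC[Si](CC)(CC)OC1(CC1)/C=C(\C)CC[C@@](O[Si](C)(C)C(C)(C)C)(C(C)C)C#C | intermediate
12 | (3R,8aR)-3-[(tert-butyldimethylsilyl)oxy]-8a-methyl-3-(propan-2-yl)-7-[(triethylsilyl)oxy]-1,2,3,5,6,8a-hexahydroazulene (not isolated) | C[C@]12CC[C@@](O[Si](C)(C)C(C)(C)C)(C(C)C)C1=CCCC(O[Si](CC)(CC)CC)=C2 | intermediate
13 | (3R,8aR)-3-[(tert-butyldimethylsilyl)oxy]-8a-methyl-3-(propan-2-yl)-2,3,5,6,8,8a-hexahydroazulen-7(1H)-one | C[C@]12CC[C@@](O[Si](C)(C)C(C)(C)C)(C(C)C)C1=CCCC(=O)C2 | intermediate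
14 | lithium (3R,8aR)-3-[(tert-butyldimethylsilyl)oxy]-8a-methyl-3-(propan-2-yl)-1,2,3,5,8,8a-hexahydroazulen-7-olate (not isolated) | C[C@]12CC[C@@](O[Si](C)(C)C(C)(C)C)(C(C)C)C1=CCC=C(O[Li])C2 | intermediate
15 | (3R,8aR)-3-[(tert-butyldimethylsilyl)oxy]-6,8a-dimethyl-3-(propan-2-yl)-2,3,5,6,8,8a-hexahydroazulen-7(1H)-one, C6 epimers | C[C@]12CC[C@@](O[Si](C)(C)C(C)(C)C)(C(C)C)C1=CCC(C)C(=O)C2 | intermediate
16 | 7-ethylene ketal (spiro-1,3-dioxolane) of 15, C6 epimers | C[C@]12CC[C@@](O[Si](C)(C)C(C)(C)C)(C(C)C)C1=CCC(C)C3(OCCO3)C2 | intermediate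
17 | C4-boranyl adduct of 16, boron and H-3a on the face opposite the 8a-methyl (not isolated) | B[C@H]1CC(C)C2(OCCO2)C[C@@]3(C)CC[C@@](O[Si](C)(C)C(C)(C)C)(C(C)C)[C@H]13 | intermediate
18 | (3R,3aS,4S,8aR)-3-[(tert-butyldimethylsilyl)oxy]-7,7-(ethylenedioxy)-6,8a-dimethyl-3-(propan-2-yl)decahydroazulen-4-ol, C6 epimers | O[C@H]1CC(C)C2(OCCO2)C[C@@]3(C)CC[C@@](O[Si](C)(C)C(C)(C)C)(C(C)C)[C@H]13 | intermediate
19 | 4-methoxybenzoyl chloride | COc1ccc(cc1)C(Cl)=O | starting material
20 | (3R,3aS,4S,8aR)-3-[(tert-butyldimethylsilyl)oxy]-7,7-(ethylenedioxy)-6,8a-dimethyl-3-(propan-2-yl)decahydroazulen-4-yl 4-methoxybenzoate, C6 epimers | COc1ccc(cc1)C(=O)O[C@H]1CC(C)C2(OCCO2)C[C@@]3(C)CC[C@@](O[Si](C)(C)C(C)(C)C)(C(C)C)[C@H]13 | intermediate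
21 | (3R,3aS,4S,8aR)-3-hydroxy-6,8a-dimethyl-7-oxo-3-(propan-2-yl)decahydroazulen-4-yl 4-methoxybenzoate, C6 epimers | COc1ccc(cc1)C(=O)O[C@H]1CC(C)C(=O)C[C@@]2(C)CC[C@@](O)(C(C)C)[C@H]12 | intermediate
22 | (3R,3aS,4S,8aR)-3-hydroxy-6,8a-dimethyl-7-oxo-3-(propan-2-yl)-1,2,3,3a,4,7,8,8a-octahydroazulen-4-yl 4-methoxybenzoate | COc1ccc(cc1)C(=O)O[C@H]1C=C(C)C(=O)C[C@@]2(C)CC[C@@](O)(C(C)C)[C@H]12 | intermediate
23 | (3R,3aS,4S,7R,8aR)-3,7-dihydroxy-6,8a-dimethyl-3-(propan-2-yl)-1,2,3,3a,4,7,8,8a-octahydroazulen-4-yl 4-methoxybenzoate (CNP0251753.2) | COc1ccc(cc1)C(=O)O[C@H]1C=C(C)[C@H](O)C[C@@]2(C)CC[C@@](O)(C(C)C)[C@H]12 | target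

**Step count and risks**

Total step count: 14. Longest linear sequence: 14 steps (1 to 23).

Steps most likely to fail, with fallbacks:

Step 7. The remote C4 centre may discriminate the two faces of the trisubstituted alkene poorly, so that the C1 epimer forms alongside. Insertion at the congested C1/C5 pair may also be slow enough for ring expansion of the siloxyvinylcyclopropane to compete. The fallback gives up substrate control for catalyst control. It sets out from enyne 11 and uses a cationic monovalent rhodium complex of a chiral bisphosphine, made from [Rh(cod)Cl]2, AgSbF6 and (R)- or (S)-BINAP in 1,2-dichloroethane at 60–70 °C. The ligand enantiomer is chosen so that the catalyst, not C4, selects the alkene face (double stereodifferentiation, known for asymmetric (5+2) cycloadditions of tethered vinylcyclopropanes). The cationic catalyst also works at lower temperature. The same buffered fluoride work-up brings the route back at ketone 13. No new compound arises (F0).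

Step 10. Borane may attack the face that carries the angular methyl (the isopropyl group overriding it), which would give the cis-fused C5/C6 epimer pair, or it may add sluggishly to an alkene flanked by two quaternary carbons. The fallback replaces the single syn addition by an epoxide rearrangement followed by a thermodynamic reduction, so that a preference for that face becomes useful. It sets out from ketal 16. mCPBA (NaHCO3, CH2Cl2, 0 °C) should give the epoxide on the angular-methyl face, the α-epoxide of 16 F1. BF3·OEt2 (CH2Cl2, −78 °C) opens it at the tertiary C5 with a 1,2-hydride shift from C6 (Meinwald rearrangement), which delivers hydrogen to the opposite face of C5 and gives the trans-fused C6 ketone F2. Dissolving-metal reduction (Li, NH3/THF, EtOH, −78 °C) should then give the thermodynamically favoured equatorial C6 alcohol, and the route comes back at alcohol 18.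

Step 6. The aldehyde enolate may expel the tertiary β-siloxy group (E1cB elimination) faster than it is O-sulfonylated. The fallback avoids sulfonate elimination by removing one carbon and adding one back. It sets out from aldehyde 9. Piperidine (K2CO3, toluene, rt) gives the piperidine enamine of 9 F3. CuCl/O2 (MeCN, rt) cleaves the enamine C=C to the one-carbon-lower α-siloxy aldehyde (2R,5E)-2-[(tert-butyldimethylsilyl)oxy]-5-methyl-2-(propan-2-yl)-6-{1-[(triethylsilyl)oxy]cyclopropyl}hex-5-enal F4. Seyferth–Gilbert homologation with the Bestmann–Ohira reagent (K2CO3, MeOH, 0 °C to rt) restores the carbon as the terminal alkyne, and the route comes back at enyne 11.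

Further compounds
F0 | step 7 | none | none
F1 | step 10 | α-epoxide of 16 (oxirane across C3a–C4 on the face of the 8a-methyl), C6 epimers | O1[C@@H]2CC(C)C3(OCCO3)C[C@@]4(C)CC[C@@](O[Si](C)(C)C(C)(C)C)(C(C)C)[C@@]124
F2 | step 10 | trans-fused 4-ketone: 3-[(tert-butyldimethylsilyl)oxy]-7,7-(ethylenedioxy)-6,8a-dimethyl-3-(propan-2-yl)octahydroazulen-4(1H)-one with H-3a trans to the 8a-methyl, C6 epimers | O=C1CC(C)C3(OCCO3)C[C@@]4(C)CC[C@@](O[Si](C)(C)C(C)(C)C)(C(C)C)[C@H]14
F3 | step 6 | (E)-piperidine enamine of aldehyde 9 | C1CCN(CC1)/C=C/[C@](O[Si](C)(C)C(C)(C)C)(C(C)C)CC/C(C)=C/C2(O[Si](CC)(CC)CC)CC2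
F4 | step 6 | (2R,5E)-2-[(tert-butyldimethylsilyl)oxy]-5-methyl-2-(propan-2-yl)-6-{1-[(triethylsilyl)oxy]cyclopropyl}hex-5-enal | O=C[C@](O[Si](C)(C)C(C)(C)C)(C(C)C)CC/C(C)=C/C1(O[Si](CC)(CC)CC)CC1
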